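**Retrosynthetic overview**
1. The strategy rests on the benzene ring: its carbons C3' and C5' carry oxygen (OH and OMe) and both lie meta to C1', which holds the side chain (chain numbering: C1 benzylic CH2, C2 CH–OAc, C8 ketone). This 1,3,5-pattern is that of a 5-substituted cyclohexane-1,3-dione, and the mono methyl enol ether of the dione decides which oxygen ends as OMe.
2. Target 22 ⇐ diacetate 21 (aryl acetate cleaved) ⇐ diol 20 ⇐ benzyl ether phenol 19 ⇐ enol ether 18 (ring dehydrogenation) ⇐ dione 17.
3. Key disconnection: the only ring, a six-membered carbocycle, is formed late from E-enone 12 and dimethyl malonate 13 by Michael addition (ring bond C5–C6) and Claisen closure (ring bond C1–C2), with the spare ester lost as CO2.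
4. Enone 12 ⇐ cross-metathesis of methyl vinyl ketone 11 with homoallylic benzyl ether 10; C2 (R) comes from asymmetric allylboration of keto aldehyde 7.
5. 7 ⇐ ozonolysis of 1-pentylcycloheptene 5 ⇐ cycloheptanone 1 and the Grignard reagent of 1-bromopentane 2.

Key step: step 7

Remark on the chemistry: ring C5 of enol ether 18 is a stereocenter of no consequence (both epimers give 19), so 18 and the not-isolated intermediates 14–16 are drawn without configuration at their ring or branch carbons; ozonide 6 is racemic.

**Step 1**
Reactants: 1 cycloheptanone; 2 1-bromopentane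
Product: 4 1-pentylcycloheptan-1-ol, via pentylmagnesium bromide 3 (not isolated)
Conditions: Mg, THF, 40 °C; then 1, 0 °C to rt; H2O work-up
Reagents that add atoms: none
Why: Grignard formation and 1,2-addition to the unhindered ketone should give the tertiary alcohol directly.

**Step 2**
Reactants: 4 1-pentylcycloheptan-1-ol
Product: 5 1-pentylcyclohept-1-ene
Conditions: TsOH·H2O (5 mol%), toluene, reflux, Dean–Stark
Reagents that add atoms: none
Why: Acid-catalyzed E1 dehydration under equilibrating conditions should favor the endocyclic trisubstituted alkene (Zaitsev product), and any exocyclic isomer gives only volatile cycloheptanone and pentanal in step 3 and is lost there.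

**Step 3**
Reactants: 5 1-pentylcyclohept-1-ene
Product: 7 7-oxododecanal, via secondary ozonide 6 (not isolated)
Conditions: O3, CH2Cl2, −78 °C; then PPh3, −78 °C to rt
Reagents that add atoms: ozone, [O-][O+]=O
Why: Ozonolysis (Criegee mechanism) followed by reduction of the ozonide with PPh3 should cleave the ring alkene to the ketone and the aldehyde without overoxidation.

**Step 4**
Reactants: 7 7-oxododecanal
Product: 9 (R)-4-hydroxypentadec-1-en-10-one, via diisopinocampheylborinate ester 8 (not isolated)
Conditions: (−)-Ipc2BOMe (1.15 equiv), allylMgBr (1.1 equiv), Et2O, 0 °C to rt; then 7, −78 °C; then 3 M NaOH, 30% H2O2, 0 °C to rt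
Reagents that add atoms: allylmagnesium bromide, C=CC[Mg]Br, delivered as B-allyldiisopinocampheylborane of the (+)-α-pinene series, C=CCB([C@@H]1C[C@@H]2C[C@H]([C@H]1C)C2(C)C)[C@@H]1C[C@@H]2C[C@H]([C@H]1C)C2(C)C
Why: Brown asymmetric allylboration, in which the (+)-α-pinene-derived allylborane should add through a closed chair Zimmerman–Traxler transition state to the Si face of the aldehyde and so set C2 as R, while at −78 °C the aldehyde reacts far faster than the dialkyl ketone.

**Step 5**
Reactants: 9 (R)-4-hydroxypentadec-1-en-10-one
Product: 10 (R)-4-(benzyloxy)pentadec-1-en-10-one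
Conditions: BnOC(=NH)CCl3 (1.5 equiv), TfOH (5 mol%), CH2Cl2/cyclohexane, 0 °C to rt
Reagents that add atoms: benzyl 2,2,2-trichloroacetimidate, N=C(OCc1ccccc1)C(Cl)(Cl)Cl
Why: Acid-catalyzed O-benzylation with the trichloroacetimidate needs no base, so the C8 ketone is not enolized and the C–O bond at the stereocenter is never broken.

**Step 6**
Reactants: 10 (R)-4-(benzyloxy)pentadec-1-en-10-one; 11 methyl vinyl ketone
Product: 12 (R,E)-6-(benzyloxy)heptadec-3-ene-2,12-dione
Conditions: 11 (3 equiv), second-generation Grubbs catalyst RuCl2(H2IMes)(PCy3)(=CHPh) (3 mol%), CH2Cl2, 40 °C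
Reagents that add atoms: none
Why: Olefin cross-metathesis between the terminal alkene and the electron-poor, slowly homodimerizing vinyl ketone should give the E-enone selectively, driven by loss of ethene, with the benzyl ether and the dialkyl ketone inert to the ruthenium carbene.

**Step 7**
Reactants: 12 (R,E)-6-(benzyloxy)heptadec-3-ene-2,12-dione; 13 dimethyl malonate
Product: 17 (R)-5-[2-(benzyloxy)-8-oxotridecyl]cyclohexane-1,3-dione, via Michael adduct 14 (not isolated), via cyclic keto ester 15 (not isolated), via keto acid 16 (not isolated)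
Conditions: 13 (1.2 equiv), NaOMe (1.2 equiv), MeOH, 0 °C to reflux; then 2 M aq. NaOH, reflux; then aq. HCl to pH 2, 70 °C
Reagents that add atoms: none
Why: The malonate anion adds to the β-carbon of the E-enone (Michael addition, ring bond C5–C6), proton transfer gives the methyl ketone enolate of 14, and this attacks one ester carbonyl with loss of methoxide in a Claisen (Dieckmann-type) condensation that forms ring bond C1–C2 by a 6-(enolexo)-exo-trig closure to 15. The closest known reaction type is the malonate–enone Michael–Claisen annulation used for dimedone and for 5-alkylcyclohexane-1,3-diones. Deprotonation of the cyclic β-dicarbonyl product pulls both equilibria forward, hydroxide then hydrolyzes the remaining ester, and acidification with warming expels CO2 from keto acid 16. No lasting stereocenter is made, because ring C5 of 17 lies on the local mirror plane of the dione and C2 of the chain is a spectator. The step needs 1,4-addition and ring closure to outrun γ-deprotonation with loss of benzyl oxide, which the weakly basic stabilized malonate anion and the poor alkoxide leaving group should secure. Only the methyl ketone enolate can reach a six-membered ring, since the C8 ketone could close only medium rings and its self-aldol is reversible.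

**Step 8**
Reactants: 17 (R)-5-[2-(benzyloxy)-8-oxotridecyl]cyclohexane-1,3-dione
Product: 18 5-[(2R)-2-(benzyloxy)-8-oxotridecyl]-3-methoxycyclohex-2-en-1-one (both epimers at ring C5)
Conditions: TMSCHN2 (1.3 equiv), MeOH/toluene 1:3, 0 °C to rt
Reagents that add atoms: trimethylsilyldiazomethane, C[Si](C)(C)C=[N+]=[N-]
Why: O-Methylation of the acidic enol of the cyclic 1,3-dione by the diazo reagent in methanol should give the vinylogous ester without touching the non-acidic C8 ketone, and the two enol oxygens are equivalent with respect to the arene formed later.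

**Step 9**
Reactants: 18 5-[(2R)-2-(benzyloxy)-8-oxotridecyl]-3-methoxycyclohex-2-en-1-one
Product: 19 (R)-12-(benzyloxy)-13-(3-hydroxy-5-methoxyphenyl)tridecan-6-one
Conditions: DDQ (1.2 equiv), 1,4-dioxane, 100 °C
Reagents that add atoms: none
Why: Quinone dehydrogenation of a cyclohexenone to a phenol, in which DDQ should abstract hydride from ring C5 of the dienol form of the vinylogous ester and tautomerization then gives the arene, while the isolated C8 ketone enolizes far more slowly and gains no aromatic stabilization.

**Step 10**
Reactants: 19 (R)-12-(benzyloxy)-13-(3-hydroxy-5-methoxyphenyl)tridecan-6-one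
Product: 20 (R)-12-hydroxy-13-(3-hydroxy-5-methoxyphenyl)tridecan-6-one
Conditions: H2 (1 atm), 10% Pd/C, EtOAc, rt
Reagents that add atoms: none
Why: Catalytic hydrogenolysis cleaves only the O–CH2Ph bond, so C2 keeps its configuration, and a dialkyl ketone and an electron-rich arene are not reduced under these conditions.

**Step 11**
Reactants: 20 (R)-12-hydroxy-13-(3-hydroxy-5-methoxyphenyl)tridecan-6-one
Product: 21 (R)-1-(3-acetoxy-5-methoxyphenyl)-8-oxotridecan-2-yl acetate
Conditions: Ac2O (3 equiv), pyridine, DMAP (5 mol%), CH2Cl2, 0 °C to rt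
Reagents that add atoms: acetic anhydride, CC(=O)OC(C)=O
Why: DMAP-catalyzed acylation should esterify both the secondary alcohol and the phenol, with retention at C2 because only O–H bonds react.

**Step 12**
Reactants: 21 (R)-1-(3-acetoxy-5-methoxyphenyl)-8-oxotridecan-2-yl acetate
Product: 22 (R)-1-(3-hydroxy-5-methoxyphenyl)-8-oxotridecan-2-yl acetate
Conditions: NH4OAc (8 equiv), MeOH/H2O 4:1, rt
Reagents that add atoms: none
Why: Chemoselective solvolysis of an aryl acetate, since phenoxide is a far better leaving group than a secondary alkoxide, so the neutral acetate-mediated methanolysis should stop with the C2 acetate intact.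

**Compound list**
1 | cycloheptanone | O=C1CCCCCC1 | starting material
2 | 1-bromopentane | CCCCCBr | starting material
3 | pentylmagnesium bromide | CCCCC[Mg]Br | intermediate
4 | 1-pentylcycloheptan-1-ol | CCCCCC1(O)CCCCCC1 | intermediate
5 | 1-pentylcyclohept-1-ene | CCCCCC1=CCCCCC1 | intermediate
6 | 1-pentyl-8,9,10-trioxabicyclo[5.2.1]decane (secondary ozonide, racemic) | CCCCCC12CCCCCC(OO1)O2 | intermediate
7 | 7-oxododecanal | CCCCCC(=O)CCCCCC=O | intermediate
8 | (4R)-10-oxopentadec-1-en-4-yl diisopinocampheylborinate | CCCCCC(=O)CCCCC[C@H](CC=C)OB([C@@H]1C[C@@H]2C[C@H]([C@H]1C)C2(C)C)[C@@H]1C[C@@H]2C[C@H]([C@H]1C)C2(C)C | intermediate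
9 | (R)-4-hydroxypentadec-1-en-10-one | CCCCCC(=O)CCCCC[C@H](CC=C)O | intermediate
10 | (R)-4-(benzyloxy)pentadec-1-en-10-one | CCCCCC(=O)CCCCC[C@H](CC=C)OCc1ccccc1 | intermediate
11 | methyl vinyl ketone (but-3-en-2-one) | CC(=O)C=C | starting material
12 | (R,E)-6-(benzyloxy)heptadec-3-ene-2,12-dione | CCCCCC(=O)CCCCC[C@H](C/C=C/C(C)=O)OCc1ccccc1 | intermediate
13 | dimethyl malonate | COC(=O)CC(=O)OC | starting material
14 | dimethyl 2-[(6R)-6-(benzyloxy)-2,12-dioxoheptadecan-4-yl]malonate | CCCCCC(=O)CCCCC[C@H](CC(CC(C)=O)C(C(=O)OC)C(=O)OC)OCc1ccccc1 | intermediate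
15 | methyl 6-[(2R)-2-(benzyloxy)-8-oxotridecyl]-2,4-dioxocyclohexane-1-carboxylate (present as its sodium enolate) | CCCCCC(=O)CCCCC[C@H](CC1CC(=O)CC(=O)C1C(=O)OC)OCc1ccccc1 | intermediate
16 | 6-[(2R)-2-(benzyloxy)-8-oxotridecyl]-2,4-dioxocyclohexane-1-carboxylic acid | CCCCCC(=O)CCCCC[C@H](CC1CC(=O)CC(=O)C1C(=O)O)OCc1ccccc1 | intermediate
17 | (R)-5-[2-(benzyloxy)-8-oxotridecyl]cyclohexane-1,3-dione | CCCCCC(=O)CCCCC[C@H](CC1CC(=O)CC(=O)C1)OCc1ccccc1 | intermediate
18 | 5-[(2R)-2-(benzyloxy)-8-oxotridecyl]-3-methoxycyclohex-2-en-1-one (both epimers at ring C5) | CCCCCC(=O)CCCCC[C@H](CC1CC(=O)C=C(OC)C1)OCc1ccccc1 | intermediate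
19 | (R)-12-(benzyloxy)-13-(3-hydroxy-5-methoxyphenyl)tridecan-6-one | CCCCCC(=O)CCCCC[C@H](Cc1cc(O)cc(OC)c1)OCc1ccccc1 | intermediate
20 | (R)-12-hydroxy-13-(3-hydroxy-5-methoxyphenyl)tridecan-6-one | CCCCCC(=O)CCCCC[C@H](Cc1cc(O)cc(OC)c1)O | intermediate
21 | (R)-1-(3-acetoxy-5-methoxyphenyl)-8-oxotridecan-2-yl acetate | CCCCCC(=O)CCCCC[C@H](Cc1cc(OC(C)=O)cc(OC)c1)OC(C)=O | intermediate
22 | (R)-1-(3-hydroxy-5-methoxyphenyl)-8-oxotridecan-2-yl acetate | CCCCCC(=O)CCCCC[C@H](Cc1cc(O)cc(OC)c1)OC(C)=O | target

**Step count**
Total: 12 steps. Longest linear sequence: 12 steps, from cycloheptanone 1 to 22; methyl vinyl ketone 11 and dimethyl malonate 13 enter as single reagents.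

**Steps most likely to fail**

Step 9. The dehydrogenation may be unselective: hydride abstraction at the benzyl ether or next to the C8 ketone, or oxidative coupling of the electron-rich phenol as it forms. The fallback aromatizes one stage earlier, by halogenation and elimination at the doubly activated ring carbon, and lets the ester tell the two oxygens apart. It sets out from cyclic keto ester 15, collected as its sodium enolate by stopping step 7 before the hydroxide stage. Br2 in DMF at 0 °C, then warming, brominates the ring carbon between the two carbonyls and eliminates HBr to give methyl 6-[(2R)-2-(benzyloxy)-8-oxotridecyl]-2,4-dihydroxybenzoate F1. MeI (1.05 equiv) and K2CO3 in acetone should methylate only the 4-hydroxyl, since the 2-hydroxyl is held in a hydrogen bond to the ester, giving methyl 6-[(2R)-2-(benzyloxy)-8-oxotridecyl]-2-hydroxy-4-methoxybenzoate F2. NaOH in aqueous methanol at reflux gives 6-[(2R)-2-(benzyloxy)-8-oxotridecyl]-2-hydroxy-4-methoxybenzoic acid F3, an electron-rich salicylic acid that should lose CO2 on acidification and heating. The fallback comes back to the route at phenol 19.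

Step 7. Loss of benzyl alcohol from the enone by γ-deprotonation may run faster than conjugate addition, or the Claisen closure may stall at the open adduct. The fallback exchanges the roles of the two partners. It sets out from 10, which undergoes cross-metathesis with methyl acrylate (same ruthenium catalyst) to give methyl (R,E)-5-(benzyloxy)-11-oxohexadec-2-enoate F4, whose γ-hydrogens are less acidic than those of the enone. Methyl acetoacetate and NaOMe in MeOH add 1,4 to give dimethyl 2-acetyl-3-[(2R)-2-(benzyloxy)-8-oxotridecyl]pentanedioate F5. Its acetyl methyl enolate closes onto the chain ester, and the fallback comes back at cyclic keto ester 15, which the hydroxide and acid stages of step 7 carry on to 17.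

Step 4. Erosion of enantiomeric purity through a poorly organized transition state, or competing allyl transfer to the ketone on warming, would carry through to the target. The fallback moves stereocontrol from a stoichiometric chiral borane to a chiral Lewis acid catalyst acting on an achiral allyl donor (Keck allylation). It sets out from 7 and uses allyltributylstannane, (S)-BINOL and Ti(OiPr)4 (10 mol% each), 4 Å molecular sieves, CH2Cl2, −20 °C. The titanium–BINOL complex activates only the aldehyde, and the stannane is expected to attack its Si face through an open transition state. The fallback comes back at 9 and makes no compound outside the list (F0).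

**Further compounds**
F1 | step 9 | methyl 6-[(2R)-2-(benzyloxy)-8-oxotridecyl]-2,4-dihydroxybenzoate | CCCCCC(=O)CCCCC[C@H](Cc1cc(O)cc(O)c1C(=O)OC)OCc1ccccc1
F2 | step 9 | methyl 6-[(2R)-2-(benzyloxy)-8-oxotridecyl]-2-hydroxy-4-methoxybenzoate | CCCCCC(=O)CCCCC[C@H](Cc1cc(OC)cc(O)c1C(=O)OC)OCc1ccccc1
F3 | step 9 | 6-[(2R)-2-(benzyloxy)-8-oxotridecyl]-2-hydroxy-4-methoxybenzoic acid | CCCCCC(=O)CCCCC[C@H](Cc1cc(OC)cc(O)c1C(=O)O)OCc1ccccc1
F4 | step 7 | methyl (R,E)-5-(benzyloxy)-11-oxohexadec-2-enoate | CCCCCC(=O)CCCCC[C@H](C/C=C/C(=O)OC)OCc1ccccc1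
F5 | step 7 | dimethyl 2-acetyl-3-[(2R)-2-(benzyloxy)-8-oxotridecyl]pentanedioate | CCCCCC(=O)CCCCC[C@H](CC(CC(=O)OC)C(C(C)=O)C(=O)OC)OCc1ccccc1
F0 | step 4 | none | none
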